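**Retrosynthetic overview**

1. Feature: in the tetrahydrofuran ring O1–C7–C8–C8'–C9', the unsubstituted C9' methylene lies between O1 and C8', and C7', the carbon β to it, is a benzylic carbinol on the catechol arene. This O1–C9'H2–C8'–C7'(OH)Ar unit is what remains when a formaldehyde-derived oxocarbenium ion on O1 adds to a styrene C8'=C7' and water ends the cation.
2. Key disconnection (the only ring formed, step 7): O1–C9', C9'–C8' and C7'–OH, leading back to formaldehyde, water and a syn (7S,8R) homoallylic benzylic alcohol with an (E)-3,4-bis(benzyloxy)styryl group on C8.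
3. That alcohol comes from an Evans syn aldol of an (E)-4-arylbut-3-enoyl oxazolidinone (Wittig, then N-acylation) with vanillin tosylate, followed by LiBH4 cleavage and silylation of the primary C9 hydroxyl.
4. Two repairs inside the plan: the guaiacyl phenol is carried as a tosylate (acceptor arene, so the benzylic C7–O bond does not ionise under the Lewis acid), and C7', which is born from a planar cation, is fixed after ring closure by oxidation and Felkin–Anh reduction. Base, then hydrogenolysis, free the target.

Key step: step 7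

Remark: lignan locants are used throughout (ring O1–C7–C8–C8'–C9'; C9 on C8; C7' on C8'); both aldehydes, the phosphonium salt, the oxazolidinone and paraformaldehyde are taken as purchased, and the Prins product is carried on as both C7' epimers because that centre is set only in step 9.

Step 1
Reactants: 1 3,4-bis(benzyloxy)benzaldehyde; 2 (2-carboxyethyl)triphenylphosphonium bromide
Product: 4 (E)-4-[3,4-bis(benzyloxy)phenyl]but-3-enoic acid, via ylide carboxylate 3 (not isolated)
Conditions: 2, KOtBu (2.2 equiv), THF, 0 °C; then 1, 0 °C to rt; aq. HCl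
Reagents that add atoms: none
Why: Wittig olefination with the carboxylate-bearing ylide is expected to give the β,γ-unsaturated acid mainly as the E isomer with an aromatic aldehyde, styrene conjugation keeps the double bond out of conjugation with the carboxyl group, and crystallisation of the acid should remove any Z isomer.

Step 2
Reactants: 4 (E)-4-[3,4-bis(benzyloxy)phenyl]but-3-enoic acid; 5 (S)-4-benzyl-2-oxazolidinone
Product: 7 (S)-4-benzyl-3-[(E)-4-(3,4-bis(benzyloxy)phenyl)but-3-enoyl]oxazolidin-2-one, via mixed pivalic anhydride 6 (not isolated)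
Conditions: PivCl, Et3N, THF, −20 °C; then LiCl, 5, −20 °C to rt
Reagents that add atoms: none
Why: Acylation of the oxazolidinone nitrogen by the mixed pivalic anhydride under LiCl/Et3N activation is a standard mild N-acylation, and because no strong base is present the double bond should stay E and conjugated with the arene.

Step 3
Reactants: 8 vanillin
Product: 9 4-formyl-2-methoxyphenyl 4-methylbenzenesulfonate (vanillin tosylate)
Conditions: TsCl, Et3N, DMAP (cat.), CH2Cl2, 0 °C to rt
Reagents that add atoms: p-toluenesulfonyl chloride, Cc1ccc(cc1)S(=O)(=O)Cl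
Why: O-Sulfonylation of the phenol installs an electron-withdrawing protecting group that makes the future C7 arene an acceptor and that tolerates boron enolates, hydrides and Lewis acids.

Step 4
Reactants: 7 (S)-4-benzyl-3-[(E)-4-(3,4-bis(benzyloxy)phenyl)but-3-enoyl]oxazolidin-2-one; 9 vanillin tosylate
Product: 11 (S)-4-benzyl-3-[(2S,3S)-2-[(E)-2-(3,4-bis(benzyloxy)phenyl)ethenyl]-3-hydroxy-3-(3-methoxy-4-tosyloxyphenyl)propanoyl]oxazolidin-2-one, via Z boron dienolate 10 (not isolated)
Conditions: Bu2BOTf, i-Pr2NEt, CH2Cl2, 0 °C; then 9, −78 to 0 °C; pH 7 buffer, MeOH, H2O2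
Reagents that add atoms: none
Why: Evans syn aldol reaction, in which the Z boron dienolate should react at its α-carbon through a Zimmerman–Traxler chair on the enolate face away from the benzyl group of the auxiliary, setting C8 and C7 together as the syn (2S,3S) adduct, the arrangement that is 7S,8R in the later compounds (the C8 descriptor changes only through the priority order).

Step 5
Reactants: 11 the syn aldol adduct
Product: 12 4-[(1S,2R,3E)-4-[3,4-bis(benzyloxy)phenyl]-1-hydroxy-2-(hydroxymethyl)but-3-en-1-yl]-2-methoxyphenyl 4-methylbenzenesulfonate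
Conditions: LiBH4, MeOH (1 equiv), THF, 0 °C
Reagents that add atoms: none
Why: Reductive cleavage of the N-acyl oxazolidinone with LiBH4 (hydride attack at the exocyclic imide carbonyl) should give the 1,3-diol and return the auxiliary, with the aryl sulfonate, benzyl ethers and styrene untouched and no stereocentre involved.

Step 6
Reactants: 12 the (7S,8R) 1,3-diol
Product: 13 4-[(1S,2R,3E)-4-[3,4-bis(benzyloxy)phenyl]-2-[(tert-butyldiphenylsilyloxy)methyl]-1-hydroxybut-3-en-1-yl]-2-methoxyphenyl 4-methylbenzenesulfonate
Conditions: TBDPSCl, imidazole, CH2Cl2, 0 °C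
Reagents that add atoms: tert-butyl(chloro)diphenylsilane, CC(C)(C)[Si](Cl)(c1ccccc1)c1ccccc1
Why: Selective O-silylation of the primary hydroxyl of the 1,3-diol by the bulky silyl chloride leaves the secondary benzylic C7 hydroxyl free for the next step and puts a non-coordinating, non-participating group on C9.

Step 7
Reactants: 13 the syn homoallylic benzylic alcohol; 14 formaldehyde (as paraformaldehyde)
Product: 17 (7S,8R,8'S)-tetrahydrofuran carbinol as both C7' epimers, via oxocarbenium ion 15 (not isolated), via benzylic cation 16 (not isolated)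
Conditions: (CH2O)n (3 equiv), In(OTf)3 (10 mol %), H2O (2 equiv), CH2Cl2 (dilute), 0 °C to rt; aq. NaHCO3
Reagents that add atoms: water, O
Why: The Lewis acid turns the hemiformal of the C7 hydroxyl into oxocarbenium ion 15 (O1=C9'H2), C9' adds to C8' of the E-styrene to give benzylic cation 16, and water (set free in the condensation and present in slight excess) captures C7'. The closest known reaction type is the oxonium-Prins cyclisation of styrenyl homoallylic alcohols with aldehydes to 2,3-disubstituted tetrahydrofurans, run here with a water-tolerant metal triflate so that the cation ends as the alcohol. The ring O1–C7–C8–C8'–C9' closes in the 5-exo-trig mode and not 6-endo, because only 5-exo places the charge on C7' next to the 3,4-bis(benzyloxy)phenyl donor. C8' should be set trans to the C8 silyloxymethyl group through an envelope transition state with the C7 aryl, C8 and C8' substituents pseudo-equatorial; C7' comes from a long-lived planar cation, so alkene geometry does not control it, and with C8'–H eclipsing the arene (A(1,3) strain) water should enter mainly anti to the C8 branch (the 7'S epimer) or unselectively, which is why both epimers are carried on and C7' is reset in steps 8 and 9. The step needs oxocarbenium formation at O1 to outrun ionisation of the benzylic C7–O bond, 2-oxonia-Cope shift and Friedel–Crafts capture of 16 by the C7 arene; the electron-withdrawing tosyloxy group on that arene secures all three, and the electron-rich styrene secures fast 5-exo attack.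

Step 8
Reactants: 17 the tetrahydrofuran carbinol (both C7' epimers)
Product: 18 4-[(2S,3R,4S)-4-[3,4-bis(benzyloxy)benzoyl]-3-[(tert-butyldiphenylsilyloxy)methyl]oxolan-2-yl]-2-methoxyphenyl 4-methylbenzenesulfonate
Conditions: Dess–Martin periodinane, CH2Cl2, 0 °C to rt
Reagents that add atoms: none
Why: Dess–Martin oxidation of the secondary benzylic alcohol should merge both C7' epimers into one aryl ketone, and the C8' centre α to the carbonyl already holds the more stable trans arrangement to C8, so enolisation cannot erode it.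

Step 9
Reactants: 18 the C7' ketone
Product: 19 4-[(2S,3R,4S)-4-{(R)-[3,4-bis(benzyloxy)phenyl](hydroxy)methyl}-3-[(tert-butyldiphenylsilyloxy)methyl]oxolan-2-yl]-2-methoxyphenyl 4-methylbenzenesulfonate
Conditions: LiBH(s-Bu)3 (L-Selectride), THF, −78 °C; H2O
Reagents that add atoms: none
Why: Felkin–Anh reduction of the α-branched aryl ketone by a bulky hydride: with the larger C8 ring branch anti to the incoming hydride and the C9' methylene on the carbonyl-oxygen side, attack should come from the face that gives the 7'R carbinol (a chelate between the carbonyl and O1 would expose the same face).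

Step 10
Reactants: 19 the (7'R) carbinol
Product: 20 4-[(2S,3R,4S)-4-{(R)-[3,4-bis(benzyloxy)phenyl](hydroxy)methyl}-3-(hydroxymethyl)oxolan-2-yl]-2-methoxyphenol
Conditions: KOH, MeOH/THF/H2O, 55 °C; AcOH to pH 6
Reagents that add atoms: none
Why: Alkaline hydrolysis in which hydroxide or methoxide attacks sulfur of the aryl sulfonate (S–O cleavage) and silicon of the silyl ether, while benzyl ethers, the tetrahydrofuran and both carbinols are stable to base and the catechol stays benzylated, so no air-sensitive catecholate is exposed.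

Step 11
Reactants: 20 the catechol bis(benzyl) ether
Product: 21 4-{(R)-hydroxy[(3S,4R,5S)-4-(hydroxymethyl)-5-(4-hydroxy-3-methoxyphenyl)oxolan-3-yl]methyl}benzene-1,2-diol (target)
Conditions: H2 (1 atm), Pd/C (10 wt %), EtOAc/MeOH, rt
Reagents that add atoms: none
Why: Catalytic hydrogenolysis of the two aryl benzyl ethers over Pd/C should, under neutral conditions, be much faster than cleavage of the benzylic C7–O1 and C7'–OH bonds, so the reaction is stopped when hydrogen uptake for two benzyl groups is complete.

**Compound list**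

1 | 3,4-bis(benzyloxy)benzaldehyde | O=Cc1ccc(OCc2ccccc2)c(OCc2ccccc2)c1 | starting material
2 | (2-carboxyethyl)triphenylphosphonium bromide | [Br-].OC(=O)CC[P+](c1ccccc1)(c1ccccc1)c1ccccc1 | starting material
3 | potassium 3-(triphenylphosphoranylidene)propanoate (ylide carboxylate, not isolated) | [K+].[O-]C(=O)CC=P(c1ccccc1)(c1ccccc1)c1ccccc1 | intermediate
4 | (E)-4-[3,4-bis(benzyloxy)phenyl]but-3-enoic acid | OC(=O)C/C=C/c1ccc(OCc2ccccc2)c(OCc2ccccc2)c1 | intermediate
5 | (S)-4-benzyl-2-oxazolidinone | O=C1N[C@@H](Cc2ccccc2)CO1 | starting material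
6 | (E)-4-[3,4-bis(benzyloxy)phenyl]but-3-enoic pivalic anhydride (not isolated) | CC(C)(C)C(=O)OC(=O)C/C=C/c1ccc(OCc2ccccc2)c(OCc2ccccc2)c1 | intermediate
7 | (S)-4-benzyl-3-[(E)-4-(3,4-bis(benzyloxy)phenyl)but-3-enoyl]oxazolidin-2-one | O=C1OC[C@H](Cc2ccccc2)N1C(=O)C/C=C/c1ccc(OCc2ccccc2)c(OCc2ccccc2)c1 | intermediate
8 | vanillin (4-hydroxy-3-methoxybenzaldehyde) | COc1cc(C=O)ccc1O | starting material
9 | 4-formyl-2-methoxyphenyl 4-methylbenzenesulfonate | COc1cc(C=O)ccc1OS(=O)(=O)c1ccc(C)cc1 | intermediate
10 | Z dibutylboron dienolate of 7 (not isolated) | CCCCB(CCCC)O/C(=C\C=C\c1ccc(OCc2ccccc2)c(OCc2ccccc2)c1)N1[C@@H](Cc2ccccc2)COC1=O | intermediate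
11 | (S)-4-benzyl-3-[(2S,3S)-2-[(E)-2-(3,4-bis(benzyloxy)phenyl)ethenyl]-3-hydroxy-3-(3-methoxy-4-tosyloxyphenyl)propanoyl]oxazolidin-2-one | COc1cc([C@@H](O)[C@@H](C(=O)N2[C@@H](Cc3ccccc3)COC2=O)/C=C/c2ccc(OCc3ccccc3)c(OCc3ccccc3)c2)ccc1OS(=O)(=O)c1ccc(C)cc1 | intermediate
12 | 4-[(1S,2R,3E)-4-[3,4-bis(benzyloxy)phenyl]-1-hydroxy-2-(hydroxymethyl)but-3-en-1-yl]-2-methoxyphenyl 4-methylbenzenesulfonate | COc1cc([C@@H](O)[C@@H](CO)/C=C/c2ccc(OCc3ccccc3)c(OCc3ccccc3)c2)ccc1OS(=O)(=O)c1ccc(C)cc1 | intermediate
13 | 4-[(1S,2R,3E)-4-[3,4-bis(benzyloxy)phenyl]-2-[(tert-butyldiphenylsilyloxy)methyl]-1-hydroxybut-3-en-1-yl]-2-methoxyphenyl 4-methylbenzenesulfonate (key-step precursor) | COc1cc([C@@H](O)[C@@H](CO[Si](c2ccccc2)(c2ccccc2)C(C)(C)C)/C=C/c2ccc(OCc3ccccc3)c(OCc3ccccc3)c2)ccc1OS(=O)(=O)c1ccc(C)cc1 | intermediate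
14 | formaldehyde (used as paraformaldehyde) | C=O | starting material
15 | O1-methylidene oxocarbenium ion of 13 (not isolated) | COc1cc([C@@H]([O+]=C)[C@@H](CO[Si](c2ccccc2)(c2ccccc2)C(C)(C)C)/C=C/c2ccc(OCc3ccccc3)c(OCc3ccccc3)c2)ccc1OS(=O)(=O)c1ccc(C)cc1 | intermediate
16 | (7S,8R,8'S)-tetrahydrofuran with benzylic cation at C7' (not isolated) | COc1cc([C@H]2OC[C@@H]([CH+]c3ccc(OCc4ccccc4)c(OCc4ccccc4)c3)[C@@H]2CO[Si](c5ccccc5)(c5ccccc5)C(C)(C)C)ccc1OS(=O)(=O)c1ccc(C)cc1 | intermediate
17 | 4-[(2S,3R,4S)-4-{[3,4-bis(benzyloxy)phenyl](hydroxy)methyl}-3-[(tert-butyldiphenylsilyloxy)methyl]oxolan-2-yl]-2-methoxyphenyl 4-methylbenzenesulfonate, both C7' epimers (key-step product) | COc1cc([C@H]2OC[C@@H](C(O)c3ccc(OCc4ccccc4)c(OCc4ccccc4)c3)[C@@H]2CO[Si](c5ccccc5)(c5ccccc5)C(C)(C)C)ccc1OS(=O)(=O)c1ccc(C)cc1 | intermediate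
18 | 4-[(2S,3R,4S)-4-[3,4-bis(benzyloxy)benzoyl]-3-[(tert-butyldiphenylsilyloxy)methyl]oxolan-2-yl]-2-methoxyphenyl 4-methylbenzenesulfonate | COc1cc([C@H]2OC[C@@H](C(=O)c3ccc(OCc4ccccc4)c(OCc4ccccc4)c3)[C@@H]2CO[Si](c5ccccc5)(c5ccccc5)C(C)(C)C)ccc1OS(=O)(=O)c1ccc(C)cc1 | intermediate
19 | 4-[(2S,3R,4S)-4-{(R)-[3,4-bis(benzyloxy)phenyl](hydroxy)methyl}-3-[(tert-butyldiphenylsilyloxy)methyl]oxolan-2-yl]-2-methoxyphenyl 4-methylbenzenesulfonate (protected target with free 7'R hydroxyl) | COc1cc([C@H]2OC[C@@H]([C@@H](O)c3ccc(OCc4ccccc4)c(OCc4ccccc4)c3)[C@@H]2CO[Si](c5ccccc5)(c5ccccc5)C(C)(C)C)ccc1OS(=O)(=O)c1ccc(C)cc1 | intermediate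
20 | 4-[(2S,3R,4S)-4-{(R)-[3,4-bis(benzyloxy)phenyl](hydroxy)methyl}-3-(hydroxymethyl)oxolan-2-yl]-2-methoxyphenol | COc1cc([C@H]2OC[C@@H]([C@@H](O)c3ccc(OCc4ccccc4)c(OCc4ccccc4)c3)[C@@H]2CO)ccc1O | intermediate
21 | 4-{(R)-hydroxy[(3S,4R,5S)-4-(hydroxymethyl)-5-(4-hydroxy-3-methoxyphenyl)oxolan-3-yl]methyl}benzene-1,2-diol (7S,8R,8'S,7'R) | COc1cc([C@H]2OC[C@@H]([C@@H](O)c3ccc(O)c(O)c3)[C@@H]2CO)ccc1O | target

**Step count and risk**

Total step count: 11. Longest linear sequence: 10 steps (steps 1, 2 and 4 to 11; step 3 is a one-step branch).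

Steps most likely to fail:

Step 7 (Prins cyclisation). What may go wrong: protonation of the electron-rich styrene and addition of the C7 hydroxyl across it, which competes with the slow ionisation of a formaldehyde hemiformal, and acid-driven re-ionisation of the product carbinol leading to oligomerisation. The fallback generates the same oxocarbenium ion without protic acid from a preformed acetal. It sets out from 13, which is converted with MOMCl and i-Pr2NEt in CH2Cl2 into the C7 methoxymethyl ether F1. F1 is then ionised with TMSOTf and 2,6-di-tert-butyl-4-methylpyridine in CH2Cl2 at −78 °C (acetal-initiated Prins cyclisation through 15 and 16), and the cation is quenched with aqueous NaHCO3. The fallback comes back to the route at 17.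

Step 9 (ketone reduction). What may go wrong: poor facial selectivity of hydride delivery, because the two ring branches on C8' differ only moderately in size. The fallback replaces substrate control by catalyst control: Corey–Bakshi–Shibata reduction of 18 with 2-methyl-CBS-oxazaborolidine (the enantiomer that delivers 19) and BH3·SMe2, in which the aryl group acts as the large substituent and the catalyst is matched with the Felkin preference for 7'R. It sets out from 18 and comes back at 19 and makes no new compound (F0).

Step 10 (combined basic deprotection). What may go wrong: incomplete cleavage of the hindered silyl ether, or O-methylation of the freed phenoxide by methyl tosylate formed when methoxide attacks sulfur. The fallback separates the two cleavages and changes their mechanisms. It sets out from 19, which is desilylated with TBAF in THF to the C9 alcohol still carrying the aryl tosylate F2. F2 is then detosylated by reductive S–O cleavage with Mg in MeOH, and the fallback comes back to the route at 20.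

Further compounds
F1 | step 7 | 4-[(1S,2R,3E)-4-[3,4-bis(benzyloxy)phenyl]-2-[(tert-butyldiphenylsilyloxy)methyl]-1-(methoxymethoxy)but-3-en-1-yl]-2-methoxyphenyl 4-methylbenzenesulfonate | COc1cc([C@@H](OCOC)[C@@H](CO[Si](c2ccccc2)(c2ccccc2)C(C)(C)C)/C=C/c2ccc(OCc3ccccc3)c(OCc3ccccc3)c2)ccc1OS(=O)(=O)c1ccc(C)cc1
F0 | step 9 | none | none
F2 | step 10 | 4-[(2S,3R,4S)-4-{(R)-[3,4-bis(benzyloxy)phenyl](hydroxy)methyl}-3-(hydroxymethyl)oxolan-2-yl]-2-methoxyphenyl 4-methylbenzenesulfonate | COc1cc([C@H]2OC[C@@H]([C@@H](O)c3ccc(OCc4ccccc4)c(OCc4ccccc4)c3)[C@@H]2CO)ccc1OS(=O)(=O)c1ccc(C)cc1
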